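**Plan**

1. Retrosynthesis (numbering: 3,7-dioxabicyclo[3.3.0]octan-2-one; C1/C5 fusion, C2=O, O3, C4–aryl, C6H2, O7, C8–aryl): the five O–benzyl bonds and a temporary C1–CO2Me bond are cut first; then C8–C1 and C6–O7 are cut together, which restores a C1–C6 bond and releases 3,4-bis(benzyloxy)benzaldehyde.
2. Enabling feature: C6 is an unsubstituted CH2 on C5 and C1 is the α-carbon of the C2 lactone carbonyl, so C1–C5–C6 can be stored as a cyclopropane fused to the lactone ring, doubly activated by C2=O and an ester on C1; opened at C6 it is a C1-nucleophile/C6-electrophile pair that takes up an aldehyde C=O.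
3. The lactone-fused cyclopropane is cut at C1–C5 and C1–C6 (carbenoid addition to a vinyl group) and at the O3–C2 ester bond, giving (S)-1-arylprop-2-en-1-ol, a malonyl unit and a diazo group; the alcohol comes from the aryl aldehyde and a vinyl Grignard reagent.
4. Forward order of rings: acyclic allylic malonate → lactone ring and cyclopropane closed in one carbenoid step → cyclopropane exchanged for the tetrahydrofuran ring (MgI2, aldehyde) → ester and benzyl groups removed.
5. Stereochemistry: C4 from lipase resolution of the allylic alcohol; C5 relayed from C4 in the cyclopropanation (aryl anti to the three-membered ring); C1 and C8 in the ring expansion (only the aldolate cis to the C5 iodomethyl arm can close, aryl exo); the final C1–H by convex-face protonation, cis fusion being compulsory.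

Key step: step 6

Remark: bicyclic locants follow the skeleton numbering above; the CIP descriptors at C1, C5 and C8 change along 8 → 12 → 13 only because substituent priorities change, no centre is inverted.

**Route**

Step 1
Reactants: 1 3,4,5-tris(benzyloxy)benzaldehyde; 2 vinylmagnesium bromide
Product: 3 (±)-1-[3,4,5-tris(benzyloxy)phenyl]prop-2-en-1-ol
Conditions: 2 (1.2 equiv), THF, −78 → 0 °C; aq. NH4Cl
Reagents that add atoms: none
Why: Grignard 1,2-addition of the vinyl nucleophile to a non-enolisable aryl aldehyde should give the allylic alcohol with the aryl benzyl ethers untouched; the new C4 centre forms racemic and is sorted in step 2.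

Step 2
Reactants: 3 (±)-1-[3,4,5-tris(benzyloxy)phenyl]prop-2-en-1-ol
Product: 4 (S)-1-[3,4,5-tris(benzyloxy)phenyl]prop-2-en-1-ol
Conditions: immobilised Candida antarctica lipase B (Novozym 435), vinyl acetate (3 equiv), toluene, 40 °C, stopped just past half conversion; chromatography
Reagents that add atoms: none
Why: Lipase-catalysed kinetic resolution by enantioselective transesterification: for aryl vinyl carbinols this lipase is expected to acylate the (R)-enantiomer (large aryl, medium vinyl, the usual size rule for secondary alcohols), so the (S)-alcohol carrying the future C4 configuration should remain and be separated from the (R)-acetate.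

Step 3
Reactants: 4 (S)-1-[3,4,5-tris(benzyloxy)phenyl]prop-2-en-1-ol; 5 methyl malonyl chloride (methyl 3-chloro-3-oxopropanoate)
Product: 6 methyl (S)-1-[3,4,5-tris(benzyloxy)phenyl]prop-2-en-1-yl malonate
Conditions: 5 (1.3 equiv), pyridine (1.5 equiv), CH2Cl2, 0 °C
Reagents that add atoms: none
Why: Esterification of the secondary alcohol with the acid chloride under mild base does not break the C4–O bond, so the configuration is retained, and the cold basic medium avoids ionisation of the electron-rich 1-arylallyl ester.

Step 4
Reactants: 6 methyl (S)-1-[3,4,5-tris(benzyloxy)phenyl]prop-2-en-1-yl malonate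
Product: 7 methyl (S)-1-[3,4,5-tris(benzyloxy)phenyl]prop-2-en-1-yl 2-diazomalonate
Conditions: 4-acetamidobenzenesulfonyl azide (1.2 equiv), Et3N (1.5 equiv), MeCN, 0 °C → rt
Reagents that add atoms: 4-acetamidobenzenesulfonyl azide, CC(=O)Nc1ccc(cc1)S(=O)(=O)N=[N+]=[N-]
Why: Regitz diazo transfer from the sulfonyl azide to the doubly activated malonate methylene, the only position in 6 acidic enough for Et3N, should give the diazomalonate without touching C4.

Step 5
Reactants: 7 methyl (S)-1-[3,4,5-tris(benzyloxy)phenyl]prop-2-en-1-yl 2-diazomalonate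
Product: 8 methyl (1R,4S,5S)-2-oxo-4-[3,4,5-tris(benzyloxy)phenyl]-3-oxabicyclo[3.1.0]hexane-1-carboxylate
Conditions: Rh2(OAc)4 (1 mol%), ClCH2CH2Cl, 70 °C, slow addition of 7
Reagents that add atoms: none
Why: Rhodium-carbenoid intramolecular cyclopropanation of the tethered vinyl group closes the lactone and the cyclopropane together (cis fusion is the only option), and the C4 aryl group should take the position anti to the forming three-membered ring, with the carbinol H eclipsing the alkene to avoid allylic strain, so C5 and C1 are set from C4.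

Step 6
Reactants: 8 methyl (1R,4S,5S)-2-oxo-4-[3,4,5-tris(benzyloxy)phenyl]-3-oxabicyclo[3.1.0]hexane-1-carboxylate; 9 3,4-bis(benzyloxy)benzaldehyde
Product: 12 methyl (1S,4S,5R,8R)-8-[3,4-bis(benzyloxy)phenyl]-2-oxo-4-[3,4,5-tris(benzyloxy)phenyl]-3,7-dioxabicyclo[3.3.0]octane-1-carboxylate, via γ-iodo magnesium enolate 10 (not isolated), via magnesium aldolate 11 (not isolated)
Conditions: 9 (1.5 equiv), MgI2 (1.0 equiv), THF, 70 °C, sealed tube
Reagents that add atoms: none
Why: MgI2 binds the two carbonyl groups on C1 and iodide opens the cyclopropane by SN2 attack at the C6 methylene to give the γ-iodo magnesium enolate 10, which adds reversibly to aldehyde 9 at C1 (C8–C1, aldolate 11); the alkoxide then displaces iodide at C6 (C6–O7) and MgI2 is returned. This is the magnesium iodide ring expansion of carbonyl-activated cyclopropanes, in which iodide opening, addition of the enolate to a C=O or C=N partner and closure by the heteroatom follow one another, applied here to a lactone-fused cyclopropane ester whose homoconjugate opening at C6 by soft nucleophiles is well established. The tetrahydrofuran ring closes in a 5-exo-tet mode. C1 is set by the C5 centre, because only the aldolate formed on the face of the iodomethyl arm can reach C6 while the other reverts by retro-aldol, so the ester ends on the convex face of a cis-fused bicycle; C8 is set in the ring-closing transition state, where the aryl group should lie exo, away from the concave face over the lactone ring. The step needs opening at C6 rather than C5, an aldol that stays reversible, and an intact benzylic C4–O3 bond: the first follows from the primary character of C6, the second from the stabilised malonate-type enolate (an ester rather than a ketone on C1 offers no competing O-alkylation to a dihydrofuran), and the third from the mildness of MgI2 toward a benzylic ester whose aryl ring bears no free phenol.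

Step 7
Reactants: 12 methyl (1S,4S,5R,8R)-8-[3,4-bis(benzyloxy)phenyl]-2-oxo-4-[3,4,5-tris(benzyloxy)phenyl]-3,7-dioxabicyclo[3.3.0]octane-1-carboxylate
Product: 13 (1S,4S,5R,8S)-8-[3,4-bis(benzyloxy)phenyl]-4-[3,4,5-tris(benzyloxy)phenyl]-3,7-dioxabicyclo[3.3.0]octan-2-one
Conditions: LiCl (3 equiv), H2O (2 equiv), DMSO, 130 °C
Reagents that add atoms: none
Why: Krapcho demethoxycarbonylation: chloride dealkylates the methyl ester, the carboxylate loses CO2 to the lactone enolate and water protonates C1 from the convex face, the only way to a cis-fused bicycle; the endocyclic C8–O7 bond lies near the enolate plane, so β-elimination is stereoelectronically disfavoured and C8 should be kept.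

Step 8
Reactants: 13 (1S,4S,5R,8S)-8-[3,4-bis(benzyloxy)phenyl]-4-[3,4,5-tris(benzyloxy)phenyl]-3,7-dioxabicyclo[3.3.0]octan-2-one
Product: 14 (1S,4S,5R,8S)-8-(3,4-dihydroxyphenyl)-4-(3,4,5-trihydroxyphenyl)-3,7-dioxabicyclo[3.3.0]octan-2-one (CNP0290035.1)
Conditions: H2 (1 atm), 10% Pd/C, EtOAc–MeOH, rt; filtration and concentration under argon
Reagents that add atoms: none
Why: Catalytic hydrogenolysis of the five aryl benzyl ethers is expected to be much faster than cleavage of the two ring benzylic C–O bonds under neutral conditions at 1 atm, so the four stereocentres should stay untouched and the polyphenol is released.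

**Compound list**

1 | 3,4,5-tris(benzyloxy)benzaldehyde | O=Cc1cc(OCc2ccccc2)c(OCc2ccccc2)c(OCc2ccccc2)c1 | starting material
2 | vinylmagnesium bromide | C=C[Mg]Br | starting material
3 | (±)-1-[3,4,5-tris(benzyloxy)phenyl]prop-2-en-1-ol | C=CC(O)c1cc(OCc2ccccc2)c(OCc2ccccc2)c(OCc2ccccc2)c1 | intermediate
4 | (S)-1-[3,4,5-tris(benzyloxy)phenyl]prop-2-en-1-ol | C=C[C@H](O)c1cc(OCc2ccccc2)c(OCc2ccccc2)c(OCc2ccccc2)c1 | intermediate
5 | methyl malonyl chloride (methyl 3-chloro-3-oxopropanoate) | COC(=O)CC(Cl)=O | starting material
6 | methyl (S)-1-[3,4,5-tris(benzyloxy)phenyl]prop-2-en-1-yl malonate | C=C[C@H](OC(=O)CC(=O)OC)c1cc(OCc2ccccc2)c(OCc2ccccc2)c(OCc2ccccc2)c1 | intermediate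
7 | methyl (S)-1-[3,4,5-tris(benzyloxy)phenyl]prop-2-en-1-yl 2-diazomalonate | C=C[C@H](OC(=O)C(=[N+]=[N-])C(=O)OC)c1cc(OCc2ccccc2)c(OCc2ccccc2)c(OCc2ccccc2)c1 | intermediate
8 | methyl (1R,4S,5S)-2-oxo-4-[3,4,5-tris(benzyloxy)phenyl]-3-oxabicyclo[3.1.0]hexane-1-carboxylate (aryl anti to the cyclopropane) | O=C1O[C@H](c2cc(OCc3ccccc3)c(OCc3ccccc3)c(OCc3ccccc3)c2)[C@H]2C[C@@]12C(=O)OC | intermediate
9 | 3,4-bis(benzyloxy)benzaldehyde | O=Cc1ccc(OCc2ccccc2)c(OCc2ccccc2)c1 | starting material
10 | iodomagnesium enolate of methyl (4S,5S)-4-(iodomethyl)-2-oxo-5-[3,4,5-tris(benzyloxy)phenyl]oxolane-3-carboxylate | COC(=O)C1=C(O[Mg]I)O[C@H](c2cc(OCc3ccccc3)c(OCc3ccccc3)c(OCc3ccccc3)c2)[C@H]1CI | intermediate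
11 | iodomagnesium alkoxide of methyl (3S,4S,5S)-3-{(R)-[3,4-bis(benzyloxy)phenyl](hydroxy)methyl}-4-(iodomethyl)-2-oxo-5-[3,4,5-tris(benzyloxy)phenyl]oxolane-3-carboxylate | O=C1O[C@H](c2cc(OCc3ccccc3)c(OCc3ccccc3)c(OCc3ccccc3)c2)[C@@H](CI)[C@@]1(C(=O)OC)[C@H](O[Mg]I)c1ccc(OCc2ccccc2)c(OCc2ccccc2)c1 | intermediate
12 | methyl (1S,4S,5R,8R)-8-[3,4-bis(benzyloxy)phenyl]-2-oxo-4-[3,4,5-tris(benzyloxy)phenyl]-3,7-dioxabicyclo[3.3.0]octane-1-carboxylate | O=C1O[C@H](c2cc(OCc3ccccc3)c(OCc3ccccc3)c(OCc3ccccc3)c2)[C@H]2CO[C@H](c3ccc(OCc4ccccc4)c(OCc4ccccc4)c3)[C@@]12C(=O)OC | intermediate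
13 | (1S,4S,5R,8S)-8-[3,4-bis(benzyloxy)phenyl]-4-[3,4,5-tris(benzyloxy)phenyl]-3,7-dioxabicyclo[3.3.0]octan-2-one | O=C1O[C@H](c2cc(OCc3ccccc3)c(OCc3ccccc3)c(OCc3ccccc3)c2)[C@H]2CO[C@H](c3ccc(OCc4ccccc4)c(OCc4ccccc4)c3)[C@@H]12 | intermediate
14 | (1S,4S,5R,8S)-8-(3,4-dihydroxyphenyl)-4-(3,4,5-trihydroxyphenyl)-3,7-dioxabicyclo[3.3.0]octan-2-one | O=C1O[C@H](c2cc(O)c(O)c(O)c2)[C@H]2CO[C@H](c3ccc(O)c(O)c3)[C@@H]12 | target

**Step count and risks**

Total steps: 8. Longest linear sequence: 8 (1 → 14); aldehyde 9 enters at step 6.

Steps most likely to fail, riskiest first: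

1. Step 6. The magnesium aldolate may displace iodide too slowly at a temperature the benzylic C4–O3 bond tolerates, so that material cycles between 8, 10 and 11 without closing; the aryl group may also be placed at C8 with poor exo preference.

2. Step 5. The carbenoid may discriminate poorly between the aryl-anti and aryl-syn transition states, or may attack the electron-rich arene instead of the vinyl group. Fallback, setting out from 6 and coming back at 8 (7 is bypassed): oxidative radical cyclisation with Mn(OAc)3·2H2O and Cu(OAc)2·H2O in AcOH at 60 °C, a known route from allylic malonates to 3-oxabicyclo[3.1.0]hexan-2-ones. The malonyl radical cyclises 5-exo onto the vinyl group with the C5 arm trans to the aryl group, and copper-mediated oxidation of the primary radical closes the cyclopropane, so no carbenoid is involved.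

3. Step 8. The long exposure needed to remove five benzyl groups may lead to hydrogenolysis of the ring benzylic C–O bonds at C4 and C8, and the pyrogallol unit may oxidise in air on work-up. Fallback, setting out from 13 and coming back at 14: non-reductive debenzylation with BCl3 and pentamethylbenzene as cation scavenger in CH2Cl2 at −78 °C, quenched cold with MeOH. The benzyl groups are transferred to the scavenger by a Lewis-acid mechanism, so the ring C–O bonds are not exposed to hydrogen; the low temperature is needed to keep them from ionising.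

**Further compounds**

F0 | step 5 | none | none
F0 | step 8 | none | none
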